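**Strategy.** The cyclobutane is cut at the ring bond between the carbon that carries pyranone C6 and the trans neighbour that carries a 4-hydroxyphenyl ring; one end is alpha to a carbonyl-derived carbon, the other benzylic, so both can hold a radical. Bridging these two carbons with nitrogen gives an all-cis pyrrolidine, the endo [3+2] adduct of a glycinate imine and methyl acrylate. Nitrogen deletion (1,1-diazene, loss of N2, collapse of the 1,4-diyl) contracts it to the cyclobutane in one operation with its stereocentres retained. Amide-directed epimerisation and C–H arylation complete the centrosymmetric core, whose two carboxyls are grown two-directionally into the 4-methoxy-2-pyranone rings.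

Key step: step 2

Remark: the target is the achiral, centrosymmetric (meso) isomer; chiral intermediates are racemic with one enantiomer drawn, and the four ring carbons are called C1 (glycine carbon, later a pyranone-bearing carbon), C2 (first aryl carbon), C3 (acrylate ester carbon) and C4 throughout.

Step 1
Reactants: 1 glycine tert-butyl ester; 2 4-(benzyloxy)benzaldehyde; 3 methyl acrylate
Product: 5 all-cis pyrrolidine 2-tert-butyl 4-methyl (2R*,4R*,5S*)-5-[4-(benzyloxy)phenyl]pyrrolidine-2,4-dicarboxylate, via glycinate imine 4 (not isolated)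
Conditions: MgSO4, toluene, rt; then methyl acrylate, AgOAc (10 mol %), Et3N (15 mol %), rt
Reagents that add atoms: none
Why: Condensation gives the (E)-imine, whose N-silver azomethine ylide (W-shaped, ester chelated) should add to the acrylate through the endo transition state of a [3+2] dipolar cycloaddition, so that the C2 ester, the C4 ester and the C5 aryl group end up all cis with the acrylate ester next to the aryl-bearing carbon.

Step 2
Reactants: 5 all-cis pyrrolidine diester
Product: 7 all-cis cyclobutane 1-tert-butyl 3-methyl 2-[4-(benzyloxy)phenyl]cyclobutane-1,3-dicarboxylate, via 1,1-diazene 6 (not isolated)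
Conditions: PhI(OH)OTs (2.5 equiv), NH2CO2NH4 (8 equiv), CF3CH2OH, 80 °C
Reagents that add atoms: none
Why: The iminoiodinane PhI=NH made in the flask aminates the ring nitrogen and a second equivalent of the trivalent-iodine oxidant turns the N-amino group into the 1,1-diazene 6, which loses N2 to a singlet 1,4-diyl that collapses to the C1–C2 bond. The closest known reaction type is the nitrogen-deletion ring contraction of 2-ester-5-aryl pyrrolidines to cyclobutanes by isodiazene extrusion. The four-membered ring closes by radical–radical recombination of the two ends of the diyl, a contraction from five to four ring atoms and not a polar exo or endo attack. No stereocentre is made from scratch: C1 and C2 come from C2 and C5 of 5 and should keep their cis relationship because the singlet diyl recombines faster than it rotates, and C3 is untouched, so the all-cis array of 5 is copied. The step needs recombination to beat beta-scission of the diyl into two acrylate-type alkenes and needs the oxidant to spare the benzyloxyphenyl ring; the ester at one radical centre and the aryl group at the other let N2 leave at 80 °C, and the free N–H is the only site the electrophilic nitrogen donor attacks.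

Step 3
Reactants: 7 all-cis cyclobutane diester
Product: 8 all-cis 2-[4-(benzyloxy)phenyl]-3-(methoxycarbonyl)cyclobutane-1-carboxylic acid
Conditions: CF3CO2H, CH2Cl2, rt
Reagents that add atoms: none
Why: Acidolysis of the tert-butyl ester (loss of isobutene) should free the C1 acid while the methyl ester, the benzyl ether and the three stereocentres stay untouched.

Step 4
Reactants: 8 all-cis acid; 9 8-aminoquinoline
Product: 10 all-cis N-(quinolin-8-yl) amide of 8 (amide at C1, aryl at C2, methyl ester at C3)
Conditions: EDC·HCl, DMAP, CH2Cl2, rt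
Reagents that add atoms: none
Why: Carbodiimide-mediated amide formation installs the N,N-bidentate auxiliary that is needed later for palladation, under conditions too mild to enolise either carbonyl.

Step 5
Reactants: 10 all-cis amide
Product: 11 C1 epimer of 10 (amide trans to the C2 aryl group and to the C3 ester; aryl and ester still cis)
Conditions: LiOtBu (1.5 equiv), toluene, 50 °C; AcOH quench
Reagents that add atoms: none
Why: Base-mediated epimerisation through the amide enolate should move the carboxamide to the face opposite the aryl and ester groups, relieving the three contiguous cis substituents, with lithium held at the amidate–quinoline site in the non-polar solvent delivering the base to C1–H in preference to C3–H.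

Step 6
Reactants: 11 trans amide; 12 1-(benzyloxy)-4-iodobenzene
Product: 13 methyl 2,4-bis[4-(benzyloxy)phenyl]-3-(quinolin-8-ylcarbamoyl)cyclobutanecarboxylate with the amide cis to the C4 aryl and trans to the C2 aryl, and the ester cis to the C2 aryl and trans to the C4 aryl
Conditions: Pd(OAc)2 (15 mol %), Ag2CO3 (1.5 equiv), PivOH (1 equiv), (CF3)2CHOH, 90 °C
Reagents that add atoms: none
Why: In this 8-aminoquinoline-directed C(sp3)–H arylation the five-membered palladacycle of divalent palladium forms at the secondary C4–H bond cis to the amide, so the new aryl group should enter cis to the amide and therefore trans to the C3 ester and to the C2 aryl group, while the hindered tertiary benzylic C2–H is not arylated.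

Step 7
Reactants: 13 diaryl amide ester
Product: 15 (1α,2β,3β,4α)-2,4-bis[4-(benzyloxy)phenyl]cyclobutane-1,3-dicarboxylic acid (centrosymmetric), via N-Boc imide 14 (not isolated)
Conditions: Boc2O, DMAP, MeCN, 50 °C; then LiOH, H2O2, THF–H2O, 0 to 40 °C; Na2SO3, then HCl
Reagents that add atoms: hydrogen peroxide (OO); lithium hydroxide ([Li+].[OH-])
Why: N-Boc activation twists the secondary amide so that hydroperoxide cleaves the exocyclic acyl–N bond, and hydroxide saponifies the methyl ester in the same pot by acyl attack, which should be faster than enolisation, so the configuration is kept.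

Step 8
Reactants: 15 diacid; 16 2,2,6-trimethyl-4H-1,3-dioxin-4-one (two molecules enter the product)
Product: 18 bis(keto-dioxinone) 1,3-bis[(2,2-dimethyl-4-oxo-4H-1,3-dioxin-6-yl)acetyl]-2,4-bis[4-(benzyloxy)phenyl]cyclobutane, via bis(acyl imidazolide) 17 (not isolated)
Conditions: CDI (2.2 equiv), THF, rt; then added to the lithium dienolate of 16 (7 equiv; from 16 and LiN(SiMe3)2, THF, −78 °C), −78 to −20 °C; AcOH quench
Reagents that add atoms: 2,2,6-trimethyl-4H-1,3-dioxin-4-one, second molecule of 16 (CC1=CC(=O)OC(C)(C)O1)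
Why: Two-directional Claisen-type C-acylation in which each acyl imidazolide group of 17 is attacked by the gamma carbon of one molecule of the dioxinone dienolate, so that two molecules of 16 are built in; the excess dienolate absorbs the imidazole N–H and deprotonates each new beta-dicarbonyl CH2, which should shield the cyclobutane methine hydrogens from enolisation.

Step 9
Reactants: 18 bis(keto-dioxinone)
Product: 19 6,6'-{(1α,2β,3β,4α)-2,4-bis[4-(benzyloxy)phenyl]cyclobutane-1,3-diyl}bis(4-hydroxy-2H-pyran-2-one)
Conditions: toluene, 110 °C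
Reagents that add atoms: none
Why: Retro-[4+2] loss of acetone from each dioxinone gives an acylketene that is trapped by the enol oxygen of the neighbouring ketone, closing both 4-hydroxy-2-pyranone rings at once under neutral conditions.

Step 10
Reactants: 19 bis(4-hydroxy-2-pyranone)
Product: 20 6,6'-{(1α,2β,3β,4α)-2,4-bis[4-(benzyloxy)phenyl]cyclobutane-1,3-diyl}bis(4-methoxy-2H-pyran-2-one)
Conditions: Me2SO4, K2CO3, acetone, 56 °C
Reagents that add atoms: dimethyl sulfate (COS(=O)(=O)OC)
Why: O-Methylation of the vinylogous acid at the 4-oxygen is the usual outcome for 6-alkyl-4-hydroxy-2-pyranones with dimethyl sulfate and carbonate, and the phenols are still masked as benzyl ethers.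

Step 11
Reactants: 20 bis(benzyl ether)
Product: 21 target, 6,6'-[(1α,2β,3β,4α)-2,4-bis(4-hydroxyphenyl)cyclobutane-1,3-diyl]bis(4-methoxy-2H-pyran-2-one)
Conditions: H2 (1 atm), Pd/C (10 wt % palladium on carbon), EtOAc–MeOH, rt
Reagents that add atoms: none
Why: Hydrogenolysis of the two benzyl aryl ethers should free the phenols, since the 4-methoxy-2-pyranone rings are reduced only slowly at 1 atm and room temperature.

**Compound list**

1 | glycine tert-butyl ester | NCC(=O)OC(C)(C)C | starting material
2 | 4-(benzyloxy)benzaldehyde | O=Cc1ccc(OCc2ccccc2)cc1 | starting material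
3 | methyl acrylate | C=CC(=O)OC | starting material
4 | tert-butyl (E)-2-{[4-(benzyloxy)benzylidene]amino}acetate | CC(C)(C)OC(=O)C/N=C/c1ccc(OCc2ccccc2)cc1 | intermediate
5 | 2-tert-butyl 4-methyl (2R*,4R*,5S*)-5-[4-(benzyloxy)phenyl]pyrrolidine-2,4-dicarboxylate (all-cis, racemic) | N1[C@@H](C(=O)OC(C)(C)C)C[C@@H](C(=O)OC)[C@H]1c1ccc(OCc2ccccc2)cc1 | intermediate
6 | 1,1-diazene (isodiazene) of 5 | [N-]=[N+]1[C@@H](C(=O)OC(C)(C)C)C[C@@H](C(=O)OC)[C@H]1c1ccc(OCc2ccccc2)cc1 | intermediate
7 | 1-tert-butyl 3-methyl all-cis-2-[4-(benzyloxy)phenyl]cyclobutane-1,3-dicarboxylate (racemic) | CC(C)(C)OC(=O)[C@@H]1[C@H](c2ccc(OCc3ccccc3)cc2)[C@H](C(=O)OC)C1 | intermediate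
8 | all-cis-2-[4-(benzyloxy)phenyl]-3-(methoxycarbonyl)cyclobutane-1-carboxylic acid | OC(=O)[C@@H]1[C@H](c2ccc(OCc3ccccc3)cc2)[C@H](C(=O)OC)C1 | intermediate
9 | 8-aminoquinoline | Nc1cccc2cccnc12 | starting material
10 | all-cis N-(quinolin-8-yl) amide of 8 | O=C(Nc1cccc2cccnc12)[C@@H]1[C@H](c2ccc(OCc3ccccc3)cc2)[C@H](C(=O)OC)C1 | intermediate
11 | C1 epimer of 10 (amide trans to aryl and ester; aryl cis to ester) | O=C(Nc1cccc2cccnc12)[C@H]1[C@H](c2ccc(OCc3ccccc3)cc2)[C@H](C(=O)OC)C1 | intermediate
12 | 1-(benzyloxy)-4-iodobenzene | Ic1ccc(OCc2ccccc2)cc1 | starting material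
13 | methyl 2,4-bis[4-(benzyloxy)phenyl]-3-(quinolin-8-ylcarbamoyl)cyclobutanecarboxylate (amide cis to C4 aryl, ester cis to C2 aryl, aryls trans, carbonyl groups trans) | O=C(Nc1cccc2cccnc12)[C@H]1[C@H](c2ccc(OCc3ccccc3)cc2)[C@H](C(=O)OC)[C@H]1c1ccc(OCc2ccccc2)cc1 | intermediate
14 | N-Boc imide of 13 | CC(C)(C)OC(=O)N(c1cccc2cccnc12)C(=O)[C@H]1[C@H](c2ccc(OCc3ccccc3)cc2)[C@H](C(=O)OC)[C@H]1c1ccc(OCc2ccccc2)cc1 | intermediate
15 | (1α,2β,3β,4α)-2,4-bis[4-(benzyloxy)phenyl]cyclobutane-1,3-dicarboxylic acid | OC(=O)[C@H]1[C@H](c2ccc(OCc3ccccc3)cc2)[C@H](C(=O)O)[C@H]1c1ccc(OCc2ccccc2)cc1 | intermediate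
16 | 2,2,6-trimethyl-4H-1,3-dioxin-4-one | CC1=CC(=O)OC(C)(C)O1 | starting material
17 | bis(acyl imidazolide) of 15 | O=C(n1ccnc1)[C@H]1[C@H](c2ccc(OCc3ccccc3)cc2)[C@H](C(=O)n2ccnc2)[C@H]1c1ccc(OCc2ccccc2)cc1 | intermediate
18 | 1,3-bis[(2,2-dimethyl-4-oxo-4H-1,3-dioxin-6-yl)acetyl]-2,4-bis[4-(benzyloxy)phenyl]cyclobutane (1α,2β,3β,4α) | CC1(C)OC(=O)C=C(CC(=O)[C@H]2[C@H](c3ccc(OCc4ccccc4)cc3)[C@H](C(=O)CC3=CC(=O)OC(C)(C)O3)[C@H]2c2ccc(OCc3ccccc3)cc2)O1 | intermediate
19 | 6,6'-{(1α,2β,3β,4α)-2,4-bis[4-(benzyloxy)phenyl]cyclobutane-1,3-diyl}bis(4-hydroxy-2H-pyran-2-one) | O=c1cc(O)cc([C@H]2[C@H](c3ccc(OCc4ccccc4)cc3)[C@H](c3cc(O)cc(=O)o3)[C@H]2c2ccc(OCc3ccccc3)cc2)o1 | intermediate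
20 | 6,6'-{(1α,2β,3β,4α)-2,4-bis[4-(benzyloxy)phenyl]cyclobutane-1,3-diyl}bis(4-methoxy-2H-pyran-2-one) | COc1cc(=O)oc([C@H]2[C@H](c3ccc(OCc4ccccc4)cc3)[C@H](c3cc(OC)cc(=O)o3)[C@H]2c2ccc(OCc3ccccc3)cc2)c1 | intermediate
21 | 6,6'-[(1α,2β,3β,4α)-2,4-bis(4-hydroxyphenyl)cyclobutane-1,3-diyl]bis(4-methoxy-2H-pyran-2-one) | COc1cc(=O)oc([C@H]2[C@H](c3ccc(O)cc3)[C@H](c3cc(OC)cc(=O)o3)[C@H]2c2ccc(O)cc2)c1 | target

**Step count.** Total: 11 steps. Longest linear sequence: 11 steps (1 and 2 to 21).

**Steps most likely to fail**

Step 2. Beta-scission of the 1,4-diyl into two acrylate-type alkenes can outrun ring closure, and the trivalent-iodine oxidant can attack the electron-rich benzyloxyphenyl ring before the nitrogen is aminated. The fallback makes the four-membered ring by a photochemical electrocyclisation; it sets out from aryl iodide 12 and amine 9, together with commercial methyl coumalate F1, and comes back at 10. Methyl coumalate F1 is irradiated (medium-pressure Hg lamp, Pyrex, CH2Cl2) to the bicyclic lactone methyl 3-oxo-2-oxabicyclo[2.2.0]hex-5-ene-6-carboxylate F2. Hydrogenation over Pd/C saturates the alkene and cleaves the allylic C–O bond to give cis-3-(methoxycarbonyl)cyclobutane-1-carboxylic acid F3. Coupling with 9 (EDC·HCl, DMAP) gives methyl cis-3-(quinolin-8-ylcarbamoyl)cyclobutane-1-carboxylate F4. Pd(OAc)2/Ag2CO3 monoarylation with a deficit of 12 then places the aryl group cis to the amide and gives 10.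

Step 5. Enolisation may occur at the ester-bearing C3 instead of, or as well as, the amide-bearing C1, which would invert the wrong centre or both. The fallback fixes the site by acidity; it sets out from acid 8 and comes back at 11. Acid 8 is converted (C6F5OH, EDC·HCl) into its all-cis pentafluorophenyl ester F5, whose C1–H is far more acidic than the C3–H of the methyl ester. Catalytic DBU in toluene at rt should then invert C1 only, giving the trans pentafluorophenyl ester F6. Aminolysis with 9 (DMAP, toluene, 80 °C) gives 11.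

Step 8. The second acylation at the hindered carbonyl groups may stall, the dienolate may be O-acylated, and the excess base may enolise the cyclobutane methines. The fallback builds the pyranones from methyl ketones; it sets out from diacid 15 and comes back at 19. Diacid 15 is converted (CDI; MeNHOMe·HCl) into the bis(N-methoxy-N-methylamide) F7, and MeMgBr gives the bis(methyl ketone) F8. Kinetic enolisation at the methyl groups (LiN(iPr)2, Me3SiCl, THF, −78 °C) gives the bis(trimethylsilyl enol ether) F9. Cyclocondensation with malonyl dichloride (Et2O, −78 °C to rt) closes both 4-hydroxy-2-pyranone rings and gives 19.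

**Further compounds**

F1 | step 2 | methyl coumalate (methyl 2-oxo-2H-pyran-5-carboxylate) | COC(=O)c1ccc(=O)oc1
F2 | step 2 | methyl 3-oxo-2-oxabicyclo[2.2.0]hex-5-ene-6-carboxylate (cis-fused, racemic) | COC(=O)C1=C[C@H]2[C@@H]1OC2=O
F3 | step 2 | cis-3-(methoxycarbonyl)cyclobutane-1-carboxylic acid | COC(=O)[C@H]1C[C@@H](C(=O)O)C1
F4 | step 2 | methyl cis-3-(quinolin-8-ylcarbamoyl)cyclobutane-1-carboxylate | COC(=O)[C@H]1C[C@@H](C(=O)Nc2cccc3cccnc23)C1
F5 | step 5 | all-cis pentafluorophenyl ester of 8 | O=C(Oc1c(F)c(F)c(F)c(F)c1F)[C@@H]1[C@H](c2ccc(OCc3ccccc3)cc2)[C@H](C(=O)OC)C1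
F6 | step 5 | C1 epimer of F5 (active ester trans to aryl and methyl ester) | O=C(Oc1c(F)c(F)c(F)c(F)c1F)[C@H]1[C@H](c2ccc(OCc3ccccc3)cc2)[C@H](C(=O)OC)C1
F7 | step 8 | bis(N-methoxy-N-methylamide) of 15 | CON(C)C(=O)[C@H]1[C@H](c2ccc(OCc3ccccc3)cc2)[C@H](C(=O)N(C)OC)[C@H]1c1ccc(OCc2ccccc2)cc1
F8 | step 8 | (1α,2β,3β,4α)-1,3-diacetyl-2,4-bis[4-(benzyloxy)phenyl]cyclobutane | CC(=O)[C@H]1[C@H](c2ccc(OCc3ccccc3)cc2)[C@H](C(C)=O)[C@H]1c1ccc(OCc2ccccc2)cc1
F9 | step 8 | bis(trimethylsilyl enol ether) of F8 | C=C(O[Si](C)(C)C)[C@H]1[C@H](c2ccc(OCc3ccccc3)cc2)[C@H](C(=C)O[Si](C)(C)C)[C@H]1c1ccc(OCc2ccccc2)cc1
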